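**Plan**

- Retrosynthesis: the 1,2-dioxane is opened at both C–O bonds (O2–C3 by intramolecular SN2 of a hydroperoxide on a C3 mesylate, O1–C6 by perhydrolysis of a C6 epoxide). C2–C3 is cut as an allylation and the ring bond C4–C5 as an olefin metathesis.
- Enabling feature: C3 can be carried as an acyl carbon, and the quaternary C6 bears a one-carbon branch (its future methyl) that can carry oxygen. A methacrylate on that C6–CH2–O arm puts C3, C4, C5 and C6 into a six-membered lactone, which closes at C4=C5 by metathesis with a vinyl group on C6.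
- Forward order: side chain C7–C17/Ph → 2-substituted allylic alcohol → asymmetric epoxidation → vinyl carbinol → methacrylate → lactone (ring 1, temporary) → hydrogenation → lactol → allylation → epoxide → hydroperoxide → 1,2-dioxane (ring 2, final) → CH2OH to CH3 → alkene to CO2H.
- Stereochemistry: C8 from (S)-3-bromo-2-methylpropan-1-ol. C6 from Sharpless epoxidation, carried through the lactone and inverted once by H2O2. C4 from hydroxyl-directed hydrogenation inside the lactone. C3 from reagent-controlled allylboration, inverted once in the SN2 ring closure.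

Key step: step 7

Remark: locants C1–C17, O1 and O2 are those of the target (C1 = carboxyl carbon; O2 on C3, O1 on C6); (8-bromooctyl)benzene, (S)-3-bromo-2-methylpropan-1-ol and (+)-Ipc2B(allyl) are assumed to be purchased.

**Route**

Step 1
Reactants: 1 (8-bromooctyl)benzene; 2 (S)-3-bromo-2-methylpropan-1-ol
Product: 4 (2R)-2-methyl-11-phenylundecan-1-ol, via (8-phenyloctyl)magnesium bromide 3 (not isolated)
Conditions: 1, Mg, THF, 50 °C; 2, i-PrMgCl (1.0 equiv), THF, −20 °C; combine, Li2CuCl4 (3 mol %), −20 °C → rt; aq. NH4Cl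
Reagents that add atoms: none
Why: Copper-catalysed sp3–sp3 Grignard cross-coupling at the primary bromide of the magnesium alkoxide of 2 should join C9 to the phenyloctyl chain, with the C8 stereocentre brought in unchanged from the chiral pool.

Step 2
Reactants: 4 (2R)-2-methyl-11-phenylundecan-1-ol
Product: 5 (2R)-1-bromo-2-methyl-11-phenylundecane
Conditions: CBr4, PPh3, CH2Cl2, 0 °C → rt
Reagents that add atoms: carbon tetrabromide, BrC(Br)(Br)Br
Why: The Appel reaction converts the primary alcohol to the bromide under neutral conditions and does not touch C8.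

Step 3
Reactants: 5 (2R)-1-bromo-2-methyl-11-phenylundecane; 6 prop-2-yn-1-ol
Product: 8 (4R)-4-methyl-2-methylidene-13-phenyltridecan-1-ol, via [(2R)-2-methyl-11-phenylundecyl]magnesium bromide 7 (not isolated)
Conditions: 5, Mg, THF, 50 °C; 6, EtMgBr (1.0 equiv), THF, 0 °C; combine, CuI (copper monoiodide, 10 mol %), −10 °C → rt; aq. NH4Cl
Reagents that add atoms: none
Why: Copper-catalysed anti-carbomagnesiation of the magnesium alkoxide of propargyl alcohol places the alkyl group on the internal alkyne carbon, giving after protonation the 2-substituted allylic alcohol that holds C6, the future C5 (=CH2) and the one-carbon arm of C6.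

Step 4
Reactants: 8 (4R)-4-methyl-2-methylidene-13-phenyltridecan-1-ol
Product: 9 [(2R)-2-[(2R)-2-methyl-11-phenylundecyl]oxiran-2-yl]methanol
Conditions: Ti(OiPr)4 (10 mol %), D-(−)-diisopropyl tartrate (12 mol %), t-BuOOH, 4 Å molecular sieves, CH2Cl2, −20 °C
Reagents that add atoms: tert-butyl hydroperoxide, CC(C)(C)OO
Why: Sharpless asymmetric epoxidation of the 2-substituted allylic alcohol with the D-(−)-tartrate should deliver oxygen to the face that gives the (R)-epoxide, so the future C6 is fixed by reagent control.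

Step 5
Reactants: 9 [(2R)-2-[(2R)-2-methyl-11-phenylundecyl]oxiran-2-yl]methanol
Product: 10 (2S)-2-[(2R)-2-methyl-11-phenylundecyl]but-3-ene-1,2-diol
Conditions: Me3S+ I− (4 equiv), n-BuLi (3.9 equiv), THF, −10 °C → rt
Reagents that add atoms: trimethylsulfonium iodide, C[S+](C)C.[I-]
Why: Sulfonium-ylide homologation of an epoxide to an allylic alcohol: the ylide opens the epoxide at its CH2 and the sulfonium salt eliminates, so that CH2 becomes the vinyl CH (C5) while the C6–O bond and its configuration are kept (the Payne shift of this epoxy alcohol is degenerate and cannot erode it).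

Step 6
Reactants: 10 (2S)-2-[(2R)-2-methyl-11-phenylundecyl]but-3-ene-1,2-diol
Product: 11 [(2S)-2-hydroxy-2-[(2R)-2-methyl-11-phenylundecyl]but-3-en-1-yl] 2-methylprop-2-enoate
Conditions: methacryloyl chloride (1.1 equiv), Et3N, DMAP (5 mol %), CH2Cl2, −40 °C → 0 °C
Reagents that add atoms: methacryloyl chloride, CC(=C)C(Cl)=O
Why: Selective O-acylation of the primary hydroxyl over the tertiary allylic one installs C3, C4 and the C4 methyl as a methacrylate tethered through the CH2–O arm of C6.

Step 7
Reactants: 11 [(2S)-2-hydroxy-2-[(2R)-2-methyl-11-phenylundecyl]but-3-en-1-yl] 2-methylprop-2-enoate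
Product: 12 (5S)-5-hydroxy-3-methyl-5-[(2R)-2-methyl-11-phenylundecyl]-5,6-dihydro-2H-pyran-2-one
Conditions: second-generation Grubbs catalyst, RuCl2(=CHPh)(PCy3)(H2IMes) (5 mol %), toluene (0.005 M), 80 °C, argon sparge
Reagents that add atoms: none
Why: Ring-closing olefin metathesis: the ruthenium alkylidene should load onto the monosubstituted vinyl group on C6, add across the methacrylate C=CH2 to a ruthenacyclobutane and cyclorevert with loss of ethene, forming the C4=C5 bond. The closest known reaction type is the ring-closing metathesis of methacrylates of homoallylic alcohols to 3-methyl-5,6-dihydro-2H-pyran-2-ones. The ring closed is the six-membered unsaturated lactone O–C3(=O)–C4=C5–C6–CH2, a six-membered closure by metathesis in which the new trisubstituted alkene can only be cis. No stereocentre is made here: C6 is untouched and C4 is left sp2 on purpose, to be set in step 8 by this ring, whose C6 hydroxyl marks one face. The step needs ring closure to beat cross-metathesis dimerisation; high dilution, the electron-poor 1,1-disubstituted partner (slow to homodimerise) and the fully substituted allylic C6 should secure this, and the free tertiary hydroxyl is tolerated.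

Step 8
Reactants: 12 (5S)-5-hydroxy-3-methyl-5-[(2R)-2-methyl-11-phenylundecyl]-5,6-dihydro-2H-pyran-2-one
Product: 13 (3S,5S)-5-hydroxy-3-methyl-5-[(2R)-2-methyl-11-phenylundecyl]oxan-2-one
Conditions: H2 (1 atm), [Ir(cod)(PCy3)(py)]PF6 (5 mol %), CH2Cl2, rt
Reagents that add atoms: none
Why: Hydroxyl-directed homogeneous hydrogenation: the cationic iridium catalyst binds the C6 hydroxyl and delivers H2 syn to it across C4=C5, so the C4 methyl ends trans to the hydroxyl and cis to the side chain, which is the configuration needed at C4.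

Step 9
Reactants: 13 (3S,5S)-5-hydroxy-3-methyl-5-[(2R)-2-methyl-11-phenylundecyl]oxan-2-one
Product: 14 (3S,5S)-3-methyl-5-[(2R)-2-methyl-11-phenylundecyl]oxane-2,5-diol (both anomers)
Conditions: i-Bu2AlH (2.2 equiv), CH2Cl2, −78 °C; Rochelle salt work-up
Reagents that add atoms: none
Why: Low-temperature hydride reduction of the lactone stops at the lactol (masked C3 aldehyde) with C4 and C6 untouched; any ring-contracted lactone formed by acyl shift to the C6 hydroxyl would be reduced to the same open-chain hydroxy aldehyde.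

Step 10
Reactants: 14 (3S,5S)-3-methyl-5-[(2R)-2-methyl-11-phenylundecyl]oxane-2,5-diol
Product: 15 (2S,4S,5R)-4-methyl-2-[(2R)-2-methyl-11-phenylundecyl]oct-7-ene-1,2,5-triol
Conditions: (+)-Ipc2B(allyl) (2.5 equiv), Et2O, −78 °C → −20 °C; then NaOH, H2O2
Reagents that add atoms: (+)-B-allyldiisopinocampheylborane, C=CCB([C@H]1C[C@H]2C[C@@H]([C@@H]1C)C2(C)C)[C@H]1C[C@H]2C[C@@H]([C@@H]1C)C2(C)C
Why: Brown allylboration through a chair Zimmerman–Traxler transition state: the (+)-reagent should add allyl to the Re face of the C3 aldehyde (open form of the lactol) under reagent control, overriding the Felkin preference and giving the C3 alcohol anti to the C4 methyl, as required before the later inversion.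

Step 11
Reactants: 15 (2S,4S,5R)-4-methyl-2-[(2R)-2-methyl-11-phenylundecyl]oct-7-ene-1,2,5-triol
Product: 17 (4R,5S)-5-methyl-6-[(2S)-2-[(2R)-2-methyl-11-phenylundecyl]oxiran-2-yl]hex-1-en-4-ol, via primary tosylate 16 (not isolated)
Conditions: TsCl (1.05 equiv), Et3N, Bu2SnO (2 mol %), CH2Cl2, 0 °C; then K2CO3, MeOH, rt
Reagents that add atoms: none
Why: Tin-catalysed monosulfonylation goes to the primary hydroxyl of the 1,2-diol, and the tertiary alkoxide then closes the epoxide by intramolecular Williamson displacement (3-exo-tet), so C6 keeps the oxygen and the configuration set in step 4.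

Step 12
Reactants: 17 (4R,5S)-5-methyl-6-[(2S)-2-[(2R)-2-methyl-11-phenylundecyl]oxiran-2-yl]hex-1-en-4-ol
Product: 18 (4R,5S)-5-methyl-6-[(2S)-2-[(2R)-2-methyl-11-phenylundecyl]oxiran-2-yl]hex-1-en-4-yl methanesulfonate
Conditions: MsCl, Et3N, CH2Cl2, −20 °C
Reagents that add atoms: methanesulfonyl chloride, CS(Cl)(=O)=O
Why: O-Sulfonylation of the only remaining hydroxyl makes C3 an SN2 electrophile with retention at C3; epoxide and alkene are inert to these conditions.

Step 13
Reactants: 18 (4R,5S)-5-methyl-6-[(2S)-2-[(2R)-2-methyl-11-phenylundecyl]oxiran-2-yl]hex-1-en-4-yl methanesulfonate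
Product: 19 (4R,5S,7R)-7-hydroperoxy-8-hydroxy-5-methyl-7-[(2R)-2-methyl-11-phenylundecyl]oct-1-en-4-yl methanesulfonate
Conditions: H2O2 (anhydrous, in Et2O, 5 equiv), H3PMo12O40 (2 mol %), Et2O, rt
Reagents that add atoms: hydrogen peroxide, OO
Why: Phosphomolybdic acid-catalysed perhydrolysis of a 2,2-disubstituted epoxide: H2O2 should attack the tertiary C6 from the back (borderline SN2), so the O–O unit enters with inversion and gives C6 its final configuration, leaving a CH2OH that is the future C6 methyl.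

Step 14
Reactants: 19 (4R,5S,7R)-7-hydroperoxy-8-hydroxy-5-methyl-7-[(2R)-2-methyl-11-phenylundecyl]oct-1-en-4-yl methanesulfonate
Product: 20 [(3R,5S,6S)-5-methyl-3-[(2R)-2-methyl-11-phenylundecyl]-6-(prop-2-en-1-yl)-1,2-dioxan-3-yl]methanol
Conditions: CsOH·H2O (1.05 equiv), DMF, 0 °C
Reagents that add atoms: none
Why: Intramolecular alkylation of the hydroperoxide anion (6-exo-tet SN2) at C3 closes the 1,2-dioxane with inversion at C3, giving the 3,4-cis arrangement; the more acidic, more nucleophilic OOH should react in preference to the primary alcohol.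

Step 15
Reactants: 20 [(3R,5S,6S)-5-methyl-3-[(2R)-2-methyl-11-phenylundecyl]-6-(prop-2-en-1-yl)-1,2-dioxan-3-yl]methanol
Product: 22 (3R,5S,6S)-3-(iodomethyl)-5-methyl-3-[(2R)-2-methyl-11-phenylundecyl]-6-(prop-2-en-1-yl)-1,2-dioxane, via primary triflate 21 (not isolated)
Conditions: Tf2O, 2,6-lutidine, CH2Cl2, −78 °C; then Bu4NI, −78 °C → rt
Reagents that add atoms: tetrabutylammonium iodide, CCCC[N+](CCCC)(CCCC)CCCC.[I-]
Why: The hindered primary alcohol is activated as its triflate and displaced by iodide (SN2), giving a radical precursor without touching the dialkyl peroxide.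

Step 16
Reactants: 22 (3R,5S,6S)-3-(iodomethyl)-5-methyl-3-[(2R)-2-methyl-11-phenylundecyl]-6-(prop-2-en-1-yl)-1,2-dioxane
Product: 23 (3S,4S,6R)-4,6-dimethyl-6-[(2R)-2-methyl-11-phenylundecyl]-3-(prop-2-en-1-yl)-1,2-dioxane
Conditions: Bu3SnH (5 equiv, 0.5 M), Et3B (0.2 equiv), air, toluene, 0 °C
Reagents that add atoms: none
Why: Radical-chain dehalogenation: at high Bu3SnH concentration the primary radical should be reduced faster than it can attack the neighbouring O–O bond, turning CH2I into the C6 methyl.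

Step 17
Reactants: 23 (3S,4S,6R)-4,6-dimethyl-6-[(2R)-2-methyl-11-phenylundecyl]-3-(prop-2-en-1-yl)-1,2-dioxane
Product: 25 2-[(3S,4S,6R)-4,6-dimethyl-6-[(2R)-2-methyl-11-phenylundecyl]-1,2-dioxan-3-yl]acetic acid, via aldehyde 24 (not isolated)
Conditions: O3, CH2Cl2, −78 °C (Sudan red end point); Me2S, −78 °C → rt; then NaClO2, NaH2PO4, 2-methylbut-2-ene, t-BuOH/H2O, 0 °C → rt
Reagents that add atoms: ozone, [O-][O+]=O; sodium chlorite, [Na+].[O-]Cl=O
Why: Ozonolysis cleaves the terminal alkene (far more reactive than the phenyl ring, and the dialkyl peroxide is inert) to the aldehyde, and Pinnick oxidation under buffered, non-basic conditions should give the acid without β-elimination of the peroxide.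

**Compound list**

1 | (8-bromooctyl)benzene | BrCCCCCCCCc1ccccc1 | starting material
2 | (S)-3-bromo-2-methylpropan-1-ol | C[C@H](CBr)CO | starting material
3 | (8-phenyloctyl)magnesium bromide | Br[Mg]CCCCCCCCc1ccccc1 | intermediate
4 | (2R)-2-methyl-11-phenylundecan-1-ol | C[C@H](CCCCCCCCCc1ccccc1)CO | intermediate
5 | (2R)-1-bromo-2-methyl-11-phenylundecane | C[C@H](CCCCCCCCCc1ccccc1)CBr | intermediate
6 | prop-2-yn-1-ol | C#CCO | starting material
7 | [(2R)-2-methyl-11-phenylundecyl]magnesium bromide | C[C@H](CCCCCCCCCc1ccccc1)C[Mg]Br | intermediate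
8 | (4R)-4-methyl-2-methylidene-13-phenyltridecan-1-ol | C[C@H](CCCCCCCCCc1ccccc1)CC(=C)CO | intermediate
9 | [(2R)-2-[(2R)-2-methyl-11-phenylundecyl]oxiran-2-yl]methanol | C[C@H](CCCCCCCCCc1ccccc1)C[C@@]1(CO)CO1 | intermediate
10 | (2S)-2-[(2R)-2-methyl-11-phenylundecyl]but-3-ene-1,2-diol | C[C@H](CCCCCCCCCc1ccccc1)C[C@@](O)(CO)C=C | intermediate
11 | [(2S)-2-hydroxy-2-[(2R)-2-methyl-11-phenylundecyl]but-3-en-1-yl] 2-methylprop-2-enoate | C[C@H](CCCCCCCCCc1ccccc1)C[C@@](O)(COC(=O)C(C)=C)C=C | intermediate
12 | (5S)-5-hydroxy-3-methyl-5-[(2R)-2-methyl-11-phenylundecyl]-5,6-dihydro-2H-pyran-2-one | C[C@H](CCCCCCCCCc1ccccc1)C[C@@]1(O)COC(=O)C(C)=C1 | intermediate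
13 | (3S,5S)-5-hydroxy-3-methyl-5-[(2R)-2-methyl-11-phenylundecyl]oxan-2-one | C[C@H](CCCCCCCCCc1ccccc1)C[C@@]1(O)COC(=O)[C@@H](C)C1 | intermediate
14 | (3S,5S)-3-methyl-5-[(2R)-2-methyl-11-phenylundecyl]oxane-2,5-diol (both anomers at C2) | C[C@H](CCCCCCCCCc1ccccc1)C[C@@]1(O)COC(O)[C@@H](C)C1 | intermediate
15 | (2S,4S,5R)-4-methyl-2-[(2R)-2-methyl-11-phenylundecyl]oct-7-ene-1,2,5-triol | C[C@H](CCCCCCCCCc1ccccc1)C[C@@](O)(CO)C[C@H](C)[C@H](O)CC=C | intermediate
16 | [(2S,4S,5R)-2,5-dihydroxy-4-methyl-2-[(2R)-2-methyl-11-phenylundecyl]oct-7-en-1-yl] 4-methylbenzenesulfonate | C[C@H](CCCCCCCCCc1ccccc1)C[C@@](O)(COS(=O)(=O)c1ccc(C)cc1)C[C@H](C)[C@H](O)CC=C | intermediate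
17 | (4R,5S)-5-methyl-6-[(2S)-2-[(2R)-2-methyl-11-phenylundecyl]oxiran-2-yl]hex-1-en-4-ol | C[C@H](CCCCCCCCCc1ccccc1)C[C@@]1(CO1)C[C@H](C)[C@H](O)CC=C | intermediate
18 | (4R,5S)-5-methyl-6-[(2S)-2-[(2R)-2-methyl-11-phenylundecyl]oxiran-2-yl]hex-1-en-4-yl methanesulfonate | C[C@H](CCCCCCCCCc1ccccc1)C[C@@]1(CO1)C[C@H](C)[C@H](OS(C)(=O)=O)CC=C | intermediate
19 | (4R,5S,7R)-7-hydroperoxy-8-hydroxy-5-methyl-7-[(2R)-2-methyl-11-phenylundecyl]oct-1-en-4-yl methanesulfonate | C[C@H](CCCCCCCCCc1ccccc1)C[C@](OO)(CO)C[C@H](C)[C@H](OS(C)(=O)=O)CC=C | intermediate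
20 | [(3R,5S,6S)-5-methyl-3-[(2R)-2-methyl-11-phenylundecyl]-6-(prop-2-en-1-yl)-1,2-dioxan-3-yl]methanol | C[C@H](CCCCCCCCCc1ccccc1)C[C@]1(CO)C[C@H](C)[C@H](CC=C)OO1 | intermediate
21 | [(3R,5S,6S)-5-methyl-3-[(2R)-2-methyl-11-phenylundecyl]-6-(prop-2-en-1-yl)-1,2-dioxan-3-yl]methyl trifluoromethanesulfonate | C[C@H](CCCCCCCCCc1ccccc1)C[C@]1(COS(=O)(=O)C(F)(F)F)C[C@H](C)[C@H](CC=C)OO1 | intermediate
22 | (3R,5S,6S)-3-(iodomethyl)-5-methyl-3-[(2R)-2-methyl-11-phenylundecyl]-6-(prop-2-en-1-yl)-1,2-dioxane | C[C@H](CCCCCCCCCc1ccccc1)C[C@]1(CI)C[C@H](C)[C@H](CC=C)OO1 | intermediate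
23 | (3S,4S,6R)-4,6-dimethyl-6-[(2R)-2-methyl-11-phenylundecyl]-3-(prop-2-en-1-yl)-1,2-dioxane | C[C@H](CCCCCCCCCc1ccccc1)C[C@]1(C)C[C@H](C)[C@H](CC=C)OO1 | intermediate
24 | 2-[(3S,4S,6R)-4,6-dimethyl-6-[(2R)-2-methyl-11-phenylundecyl]-1,2-dioxan-3-yl]acetaldehyde | C[C@H](CCCCCCCCCc1ccccc1)C[C@]1(C)C[C@H](C)[C@H](CC=O)OO1 | intermediate
25 | 2-[(3S,4S,6R)-4,6-dimethyl-6-[(2R)-2-methyl-11-phenylundecyl]-1,2-dioxan-3-yl]acetic acid | C[C@H](CCCCCCCCCc1ccccc1)C[C@]1(C)C[C@H](C)[C@H](CC(=O)O)OO1 | target

**Step count and risks**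

Total step count: 17. Longest linear sequence: 17 steps (from 1 and 2 to 25).

The three steps most likely to fail, with one fallback each:

(a) Step 13. The tertiary epoxide carbon may partly ionise, which would erode the configuration at C6; H2O2 may also attack the primary carbon, or acid may trigger a hydride shift to an aldehyde. The fallback sets out from mesylate 18 and comes back at 20, bypassing steps 13 and 14. The mesylate is displaced first by 2-methoxyprop-2-yl hydroperoxide (CsOH·H2O, DMF, 0 °C), giving with inversion at C3 the peroxyketal (2S)-2-[(2S,3S)-3-[(2-methoxypropan-2-yl)peroxy]-2-methylhex-5-en-1-yl]-2-[(2R)-2-methyl-11-phenylundecyl]oxirane F1. Aqueous acetic acid in THF unmasks it to the secondary hydroperoxide (2S)-2-[(2S,3S)-3-hydroperoxy-2-methylhex-5-en-1-yl]-2-[(2R)-2-methyl-11-phenylundecyl]oxirane F2. A trace of camphorsulfonic acid in CH2Cl2 then lets the C3–OOH open the epoxide at C6 in a 6-exo mode with inversion, which gives 20 directly. The oxygen is thus delivered to C6 by a tether instead of by free H2O2, and the order of the two C–O bond formations is reversed.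

(b) Step 16. The primary radical next to the peroxide may attack the O–O bond (epoxide formation with ring opening) before it is reduced, and the hindered iodide of step 15 may form slowly. The fallback sets out from triflate 21 and comes back at 23. The triflate is reduced directly by LiBHEt3 in THF at −78 °C, a polar hydride displacement that generates no carbon radical and needs no iodide. It makes no new compound.

(c) Step 10. Facial selectivity may be poor, because the reagent has to override the Felkin preference of the α-methyl aldehyde, and the lactol may react slowly. The fallback sets out from lactone 13 and comes back at 15. Allylmagnesium bromide (CH2=CHCH2MgBr, THF, −78 °C) is added once to 13 to give the hemiketal (3S,5S)-3-methyl-5-[(2R)-2-methyl-11-phenylundecyl]-2-(prop-2-en-1-yl)oxane-2,5-diol F3, the ring tautomer of the C3 allyl ketone. Its keto form is then reduced with LiBH(s-Bu)3 in THF at −78 °C. Hydride is now the incoming group and allyl the spectator, so Felkin–Anh addition anti to the C5 branch should give the same 3,4-anti alcohol 15 under substrate control.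

Further compounds
F1 | step 13 | (2S)-2-[(2S,3S)-3-[(2-methoxypropan-2-yl)peroxy]-2-methylhex-5-en-1-yl]-2-[(2R)-2-methyl-11-phenylundecyl]oxirane | C[C@H](CCCCCCCCCc1ccccc1)C[C@@]1(CO1)C[C@H](C)[C@@H](OOC(C)(C)OC)CC=C
F2 | step 13 | (2S)-2-[(2S,3S)-3-hydroperoxy-2-methylhex-5-en-1-yl]-2-[(2R)-2-methyl-11-phenylundecyl]oxirane | C[C@H](CCCCCCCCCc1ccccc1)C[C@@]1(CO1)C[C@H](C)[C@@H](OO)CC=C
F0 | step 16 | none | none
F3 | step 10 | (3S,5S)-3-methyl-5-[(2R)-2-methyl-11-phenylundecyl]-2-(prop-2-en-1-yl)oxane-2,5-diol (both anomers at C2) | C[C@H](CCCCCCCCCc1ccccc1)C[C@@]1(O)COC(O)(CC=C)[C@@H](C)C1
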